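**Strategy.** The target is a 1,7-diarylheptan-3-one; everything rests on building its 2,4-dihydroxy-3-methoxyphenyl ring (C1 chain, C2 OH, C3 OMe, C4 OH, C5/C6 H) from acyclic pieces. A [4+2] cycloaddition between a 2-methoxy-1,3-bis(silyloxy)butadiene (C2–C5, carrying all three oxygens) and methyl propiolate (C6–C1) forms C1–C2 and C5–C6, closes the ring and, after loss of methanol and the silyl groups, gives methyl 2,4-dihydroxy-3-methoxybenzoate, with the middle oxygen already fixed as its methyl ether and the flanking ones free. The diene comes from methyl acetoacetate in four steps. The ester carbon is then joined to 6-(4-methoxyphenyl)hexan-2-one by Claisen–Schmidt condensation, and one hydrogenation finishes the synthesis.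

Key step: step 5

Assumption: the double-bond geometries drawn for 4, 5 and 6 are nominal and mixtures would serve equally, since the C2=C3 bond of 4 becomes a single bond in 6 and the geometry of 6 disappears on aromatisation. Compounds 3, 8, 17 and 19 are racemic; none of their stereocentres reaches the target, which has none.

**Route**

Step 1
Reactants: 1 methyl acetoacetate
Product: 2 methyl 2-diazo-3-oxobutanoate
Conditions: 4-acetamidobenzenesulfonyl azide, Et3N, MeCN, 0 °C to rt
Reagents that add atoms: 4-acetamidobenzenesulfonyl azide, CC(=O)Nc1ccc(cc1)S(=O)(=O)N=[N+]=[N-]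
Why: Regitz diazo transfer, in which the enolate of the 1,3-dicarbonyl compound attacks the terminal azide nitrogen and the triazene fragments to the doubly acceptor-stabilised diazo ester and the sulfonamide, a standard reaction of acetoacetates.

Step 2
Reactants: 2 methyl 2-diazo-3-oxobutanoate
Product: 3 methyl 2-methoxy-3-oxobutanoate (racemic)
Conditions: Rh2(OAc)4 (1 mol%), MeOH (5 equiv), CH2Cl2, reflux
Reagents that add atoms: methanol, CO
Why: Rhodium-carbenoid O–H insertion, in which Rh2(OAc)4 turns the diazo ester into an electrophilic carbenoid that methanol traps through an oxonium ylide and proton shift; the new C2 stereocentre is racemic and is erased by enolisation in step 3.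

Step 3
Reactants: 3 methyl 2-methoxy-3-oxobutanoate
Product: 4 methyl (2E)-2-methoxy-3-(trimethylsilyloxy)but-2-enoate
Conditions: TMSCl, Et3N, toluene, rt; filtration under N2, distillation
Reagents that add atoms: chlorotrimethylsilane, C[Si](C)(C)Cl
Why: Silyl enol ether formation by soft enolisation, regioselective because only the C2–H flanked by both carbonyl groups is acidic enough for triethylamine, so O-silylation should give the conjugated enol ether.

Step 4
Reactants: 4 methyl (2E)-2-methoxy-3-(trimethylsilyloxy)but-2-enoate
Product: 6 (1Z)-1,2-dimethoxy-1,3-bis(trimethylsilyloxy)buta-1,3-diene, via lithium dienolate 5 (not isolated)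
Conditions: LDA (lithium diisopropylamide, LiN(iPr)2, commercial solution), THF, −78 °C; TMSCl, −78 °C to rt; hexane, filtration under Ar, used crude
Reagents that add atoms: chlorotrimethylsilane, C[Si](C)(C)Cl
Why: Second stage of the standard bis(silyl enol ether) synthesis, in which LDA removes a γ-proton of the vinylogous ester to give dienolate 5 and the hard electrophile TMSCl silylates it on oxygen to give the cross-conjugated ketene acetal diene.

Step 5
Reactants: 6 (1Z)-1,2-dimethoxy-1,3-bis(trimethylsilyloxy)buta-1,3-diene; 7 methyl propiolate
Product: 9 methyl 2,4-dihydroxy-3-methoxybenzoate, via cyclohexadiene cycloadduct 8 (not isolated)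
Conditions: 7 (1.5 equiv), toluene, 80 °C, sealed tube; then 1 M aq. HCl (cat.), THF, rt
Reagents that add atoms: none
Why: This is a thermal, normal-electron-demand Diels–Alder reaction in which the electron-rich diene 6 and the electron-poor alkyne 7 combine in an asynchronous [4+2]: the unsubstituted CH2 terminus (largest HOMO coefficient) bonds to the propiolate β-carbon (C5–C6) and the ketene acetal carbon bonds to the ester-bearing carbon (C1–C2). The closest known reaction type is the benzannulation of 1-alkoxy-1,3-bis(silyloxy)butadienes and related Danishefsky–Brassard dienes with acetylenic esters to give resorcylates, the extra 2-methoxy group being a spectator on the diene backbone. The single six-membered carbocycle is closed intermolecularly by the cycloaddition itself, both ring bonds being made in the same event, to give cyclohexa-1,4-diene 8. Dilute acid then cleaves the silyl ethers, the C2 hemiketal so formed expels methanol, and the resulting dioxo tautomer enolises to the arene, so that only the central oxygen remains as an ether. No stereocentre survives, because the ketal carbon of 8 is racemic and becomes sp2 and the diene geometry is lost in the same way. The step needs regiocontrol only, which the matched polarisation of the partners (nucleophilic methylene terminus, electrophilic β-carbon) secures by placing the ester next to the C2 oxygen.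

Step 6
Reactants: 9 methyl 2,4-dihydroxy-3-methoxybenzoate
Product: 10 methyl 2,4-bis(benzyloxy)-3-methoxybenzoate
Conditions: BnBr (2.4 equiv), K2CO3, DMF, 60 °C
Reagents that add atoms: benzyl bromide, BrCc1ccccc1
Why: Williamson etherification, in which warm K2CO3/DMF should alkylate both phenols, including the C2 hydroxyl hydrogen-bonded to the ester; benzyl is chosen because the final hydrogenation removes it without an extra step.

Step 7
Reactants: 10 methyl 2,4-bis(benzyloxy)-3-methoxybenzoate
Product: 11 [2,4-bis(benzyloxy)-3-methoxyphenyl]methanol
Conditions: LiAlH4, THF, 0 °C; H2O, aq. NaOH work-up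
Reagents that add atoms: none
Why: Hydride reduction of an aryl ester to the benzylic alcohol with LiAlH4, to which aryl benzyl and methyl ethers are inert.

Step 8
Reactants: 11 [2,4-bis(benzyloxy)-3-methoxyphenyl]methanol
Product: 12 2,4-bis(benzyloxy)-3-methoxybenzaldehyde
Conditions: activated MnO2 (10 equiv), CH2Cl2, rt
Reagents that add atoms: none
Why: Manganese dioxide oxidation, selective for benzylic alcohols, should stop at the aldehyde and leave the ethers untouched.

Step 9
Reactants: 13 4-(4-methoxyphenyl)butan-1-ol
Product: 14 1-(4-bromobutyl)-4-methoxybenzene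
Conditions: CBr4, PPh3, CH2Cl2, 0 °C to rt
Reagents that add atoms: carbon tetrabromide, BrC(Br)(Br)Br
Why: Appel reaction, in which the alkoxyphosphonium ion formed from PPh3/CBr4 is displaced by bromide in an SN2 step at the primary carbon under neutral conditions that spare the anisole.

Step 10
Reactants: 14 1-(4-bromobutyl)-4-methoxybenzene; 15 N-methoxy-N-methylacetamide
Product: 18 6-(4-methoxyphenyl)hexan-2-one, via Grignard reagent 16 (not isolated), via magnesium hemiaminal chelate 17 (not isolated)
Conditions: Mg, I2 (cat.), THF, 40 °C; 15, THF, 0 °C; 1 M aq. HCl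
Reagents that add atoms: none
Why: Weinreb ketone synthesis, in which the primary alkyl Grignard reagent 16 adds once to the N-methoxy-N-methylamide because the chelated tetrahedral intermediate 17 persists until the acidic quench, which releases the methyl ketone without over-addition.

Step 11
Reactants: 12 2,4-bis(benzyloxy)-3-methoxybenzaldehyde; 18 6-(4-methoxyphenyl)hexan-2-one
Product: 20 (1E)-1-[2,4-bis(benzyloxy)-3-methoxyphenyl]-7-(4-methoxyphenyl)hept-1-en-3-one, via aldol adduct 19 (not isolated)
Conditions: KOH, EtOH/H2O, rt
Reagents that add atoms: none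
Why: Claisen–Schmidt (crossed aldol) condensation, in which the aldehyde cannot enolise and, under reversible basic conditions, the methyl-side aldol 19 is the one that dehydrates irreversibly to the conjugated enone, whose E geometry is the thermodynamic one and is removed in step 12 in any case.

Step 12
Reactants: 20 (1E)-1-[2,4-bis(benzyloxy)-3-methoxyphenyl]-7-(4-methoxyphenyl)hept-1-en-3-one
Product: 21 1-(2,4-dihydroxy-3-methoxyphenyl)-7-(4-methoxyphenyl)heptan-3-one
Conditions: H2 (1 atm), 10% Pd/C, EtOAc, rt
Reagents that add atoms: none
Why: Heterogeneous catalytic hydrogenation over Pd/C should saturate the conjugated C=C and hydrogenolyse both aryl benzyl ethers in one operation, while the dialkyl ketone, the methyl ethers and the arenes are stable under these neutral conditions.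

**Compound list**

1 | methyl acetoacetate (methyl 3-oxobutanoate) | CC(=O)CC(=O)OC | starting material
2 | methyl 2-diazo-3-oxobutanoate | CC(=O)C(=[N+]=[N-])C(=O)OC | intermediate
3 | methyl 2-methoxy-3-oxobutanoate (racemic) | CC(=O)C(OC)C(=O)OC | intermediate
4 | methyl (2E)-2-methoxy-3-(trimethylsilyloxy)but-2-enoate | C/C(O[Si](C)(C)C)=C(\OC)C(=O)OC | intermediate
5 | lithium (1E)-1,2-dimethoxy-3-(trimethylsilyloxy)buta-1,3-dien-1-olate (lithium dienolate of 4, not isolated) | C=C(O[Si](C)(C)C)/C(OC)=C(\OC)O[Li] | intermediate
6 | (1Z)-1,2-dimethoxy-1,3-bis(trimethylsilyloxy)buta-1,3-diene | C=C(O[Si](C)(C)C)/C(OC)=C(\OC)O[Si](C)(C)C | intermediate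
7 | methyl propiolate | C#CC(=O)OC | starting material
8 | methyl 5,6-dimethoxy-4,6-bis(trimethylsilyloxy)cyclohexa-1,4-diene-1-carboxylate (racemic cycloadduct, not isolated) | COC(=O)C1=CCC(O[Si](C)(C)C)=C(OC)C1(OC)O[Si](C)(C)C | intermediate
9 | methyl 2,4-dihydroxy-3-methoxybenzoate | COC(=O)c1ccc(O)c(OC)c1O | intermediate
10 | methyl 2,4-bis(benzyloxy)-3-methoxybenzoate | COC(=O)c1ccc(OCc2ccccc2)c(OC)c1OCc1ccccc1 | intermediate
11 | [2,4-bis(benzyloxy)-3-methoxyphenyl]methanol | OCc1ccc(OCc2ccccc2)c(OC)c1OCc1ccccc1 | intermediate
12 | 2,4-bis(benzyloxy)-3-methoxybenzaldehyde | O=Cc1ccc(OCc2ccccc2)c(OC)c1OCc1ccccc1 | intermediate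
13 | 4-(4-methoxyphenyl)butan-1-ol | COc1ccc(CCCCO)cc1 | starting material
14 | 1-(4-bromobutyl)-4-methoxybenzene | COc1ccc(CCCCBr)cc1 | intermediate
15 | N-methoxy-N-methylacetamide | CON(C)C(C)=O | starting material
16 | [4-(4-methoxyphenyl)butyl]magnesium bromide (not isolated) | COc1ccc(CCCC[Mg]Br)cc1 | intermediate
17 | bromomagnesium 2-[methoxy(methyl)amino]-6-(4-methoxyphenyl)hexan-2-olate (racemic chelated tetrahedral adduct, not isolated) | COc1ccc(CCCCC(C)(O[Mg]Br)N(C)OC)cc1 | intermediate
18 | 6-(4-methoxyphenyl)hexan-2-one | COc1ccc(CCCCC(C)=O)cc1 | intermediate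
19 | 1-[2,4-bis(benzyloxy)-3-methoxyphenyl]-1-hydroxy-7-(4-methoxyphenyl)heptan-3-one (racemic aldol adduct, not isolated) | COc1ccc(CCCCC(=O)CC(O)c2ccc(OCc3ccccc3)c(OC)c2OCc2ccccc2)cc1 | intermediate
20 | (1E)-1-[2,4-bis(benzyloxy)-3-methoxyphenyl]-7-(4-methoxyphenyl)hept-1-en-3-one | COc1ccc(CCCCC(=O)/C=C/c2ccc(OCc3ccccc3)c(OC)c2OCc2ccccc2)cc1 | intermediate
21 | 1-(2,4-dihydroxy-3-methoxyphenyl)-7-(4-methoxyphenyl)heptan-3-one | COc1ccc(CCCCC(=O)CCc2ccc(O)c(OC)c2O)cc1 | target

**Step count**

Total: 12 steps. Longest linear sequence: 10 steps (steps 1–8, 11 and 12, from methyl acetoacetate); the ketone branch (steps 9 and 10) joins at step 11.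

**Steps most likely to fail**

1. Step 5 (cycloaddition and aromatisation). Desilylation or oligomerisation of the tetrasubstituted diene, or polymerisation of the alkynoate, may outrun the cycloaddition. The reaction may also stop at an open-chain conjugate adduct, or aromatisation may proceed by loss of silanol so that the C2 oxygen is kept as a methyl ether. The fallback sets out from diene 6 and replaces the alkyne by an alkene dienophile followed by a separate dehydrogenation. Diels–Alder reaction of 6 with methyl acrylate (C=CC(=O)OC; toluene, 60–80 °C) should give, with the same polarisation-controlled regiochemistry, the cyclohexene cycloadduct methyl 2,3-dimethoxy-2,4-bis(trimethylsilyloxy)cyclohex-3-ene-1-carboxylate F1. Aqueous HCl in THF should hydrolyse both the ketal and the silyl enol ether of F1 to methyl 3-methoxy-2,4-dioxocyclohexane-1-carboxylate F2; here the fate of C2 is decided by hydrolysis and not by an elimination. Dehydrogenation of F2 with DDQ in refluxing 1,4-dioxane, a known aromatisation of cyclohexane-1,3-diones to resorcinols, should then give 9, where the route is rejoined.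

2. Step 4 (formation of the bis-silyl diene). γ-Deprotonation may be incomplete, the dienolate may be silylated on carbon, and the bis(trimethylsilyl) ketene acetal may lose silicon by hydrolysis during isolation. The fallback sets out from keto ester 3 and avoids both the lithium dienolate and the labile silyl groups. Soft enolisation of both carbonyl units with TBSOTf (2.2 equiv) and Et3N in CH2Cl2 at 0 °C to rt should give in one operation (1Z)-1,3-bis(tert-butyldimethylsilyloxy)-1,2-dimethoxybuta-1,3-diene F3, which should tolerate chromatography. Heating F3 with 7 in toluene should give the cycloadduct methyl 4,6-bis(tert-butyldimethylsilyloxy)-5,6-dimethoxycyclohexa-1,4-diene-1-carboxylate F4, and aqueous HCl in THF should desilylate and aromatise F4 to 9, where the route is rejoined.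

3. Step 11 (Claisen–Schmidt condensation). Under equilibrating base the ketone may also enolise on its methylene side, the product enone may condense with a second aldehyde molecule, and the electron-rich aldehyde may react sluggishly. The fallback sets out from ketone 18 and uses a directed aldol addition with a separate dehydration. Kinetic deprotonation of 18 at the methyl group with LDA in THF at −78 °C should give lithium 6-(4-methoxyphenyl)hex-1-en-2-olate F5. Addition of aldehyde 12 and a quench with acetic acid at −78 °C should give the β-hydroxy ketone 19 as an isolated compound. Acid-catalysed dehydration of 19 (p-TsOH cat., toluene, 50 °C), favoured by the electron-rich benzylic position, should give 20, where the route is rejoined.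

**Further compounds**

F1 | step 5 | methyl 2,3-dimethoxy-2,4-bis(trimethylsilyloxy)cyclohex-3-ene-1-carboxylate (racemic diastereomer mixture) | COC(=O)C1CCC(O[Si](C)(C)C)=C(OC)C1(OC)O[Si](C)(C)C
F2 | step 5 | methyl 3-methoxy-2,4-dioxocyclohexane-1-carboxylate (stereoisomer and tautomer mixture) | COC(=O)C1CCC(=O)C(OC)C1=O
F3 | step 4 | (1Z)-1,3-bis(tert-butyldimethylsilyloxy)-1,2-dimethoxybuta-1,3-diene | C=C(O[Si](C)(C)C(C)(C)C)/C(OC)=C(\OC)O[Si](C)(C)C(C)(C)C
F4 | step 4 | methyl 4,6-bis(tert-butyldimethylsilyloxy)-5,6-dimethoxycyclohexa-1,4-diene-1-carboxylate (racemic) | COC(=O)C1=CCC(O[Si](C)(C)C(C)(C)C)=C(OC)C1(OC)O[Si](C)(C)C(C)(C)C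
F5 | step 11 | lithium 6-(4-methoxyphenyl)hex-1-en-2-olate | C=C(O[Li])CCCCc1ccc(OC)cc1
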